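The runs were computed with constants of no real substance; the scatter is artificial.

Which flask holds more intermediate at the end, hot Saturday's or cool Thursday's?

all flasks: gas 100 mM (held)
- ochre: starting material 0.60 M; temperature 78 °C; run made earlier
- grey: starting material 2.4 M; temperature 94 °C; run made earlier
- Saturday's: starting material 1.2 M; temperature 100 °C; time 10 min
- Thursday's: starting material 1.2 M; temperature 70 °C; time 10 min

| run | time / min | intermediate / % | product / % | starting material / % |
|---|---|---|---|---|
| ochre | 1.33 | 30.5 | 3.4 | 62.2 |
| ochre | 3.00 | 49.5 | 12.5 | 35.0 |
| ochre | 8.00 | 37.7 | 49.8 | 11.7 |
| ochre | 20.0 | 7.6 | 87.4 | 2.2 |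
| grey | 0.833 | 3.7 | 2.5 | 92.9 |
| grey | 2.00 | 10.5 | 9.6 | 82.6 |
| grey | 4.00 | 14.6 | 23.6 | 65.1 |
| grey | 6.00 | 13.1 | 41.9 | 46.3 |

(each reading ± 1 percentage point)

- the best flask by amount of intermediate, in percent of the starting material charged; "all alike" if 1.5 percentage points covers them all (Saturday's / Thursday's / all alike)
- amount of intermediate at the end, in percent of the starting material charged, Saturday's
- amount of intermediate at the end, in percent of the starting material charged, Thursday's

We watch two things: how fast intermediate drains and how fast it is fed. Between its second and third readings, the ochre run gains product at 0.171 /min of the intermediate standing. The hotter grey run, between its last two readings, gives 0.661 /min. Spacing these by temperature on a log scale, we reckon 1.10 /min for Saturday's and 0.0871 /min for Thursday's.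

But grey's starting material falls evenly, which suggests coupling partner arriving from the gas at a steady pace. We assume the same amount per minute in the new flasks. Their charge is half grey's, so each should lose 0.181 /min of its charge.

Dividing this loss by the drain cancels the minutes, giving 16.6% for Saturday's and 208% for Thursday's. This is the balance level, the fraction of the charge at which intermediate drains as fast as it is fed (a steady state). Saturday's level lies below the charge, so we expect intermediate to stall low there. Thursday's lies above the charge, so we expect intermediate there to climb as long as the feed holds, and at this pace the whole charge lasts 5.52 min.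

The forecast gives Thursday's, with 3% for Saturday's and 51% for Thursday's, where "intermediate builds and barely drains".

The flasks give 3.16% for Saturday's and 54.7% for Thursday's, so Thursday's leads, as forecast.

    starting material + coupling partner ⇌ intermediate (K = 6.90 /M, k = 62.0 /M/min, Ea = 76.0 kJ/mol, ΔH = −78.0 kJ/mol)
    intermediate → product (k = 1.00 /min, Ea = 92.0 kJ/mol)
    gas ⇌ coupling partner, rate k3*(csat - [coupling partner]) (kL = 2.70 /min)
    2 coupling partner → homo dimer (k = 0.880 /M/min, Ea = 72.0 kJ/mol)
    (constants at 100 °C)

Between 5.00 min and 10.0 min, Thursday's starting material loses 0.0460 /min of the charge, slower than the feed we assumed. Over the same minutes Thursday's product gains 0.0789 /min of the intermediate standing, which puts the level at 58.3%, while intermediate stands at 53.0%, then 54.7%. The neighbour is Thursday's flask read at 2.50 min. Its starting material has lost 0.147 /min on average, which on our reckoned drain gives a level of 169%, while its intermediate stands at 33.5%.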